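(Its constants were chosen freely; the rest is arithmetic.)

I read this flask at 3.0 d; its charges, steps and questions are these.

starting material 0.10 M; second substrate 2.00 equiv; partner 0.500 equiv; protic impurity 0.0100 M; free catalyst 0.087 mol%; time 3.0 d

    starting material + free catalyst ⇌ catalyst intermediate A (K1 = 10 L mol⁻¹, k1 = 6.6 L mol⁻¹ s⁻¹)
    partner + catalyst intermediate A → free catalyst + target (k2 = 1.1 L mol⁻¹ s⁻¹)
    second substrate + free catalyst ⇌ catalyst intermediate B (K3 = 1.9 L mol⁻¹, k3 = 8.9 L mol⁻¹ s⁻¹)
    partner + catalyst intermediate B → free catalyst + second product (k4 = 0.89 L mol⁻¹ s⁻¹)
    partner + protic impurity → quenched reagent (k5 = 0.0015 L mol⁻¹ s⁻¹)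
    free catalyst → spent catalyst (k6 = 9.2 × 10⁻⁵ s⁻¹)
    free catalyst ⇌ dormant form (K7 = 0.73, k7 = 9.0 × 10⁻⁶ s⁻¹)

* part of the starting material gone at 3.0 d
* the target standing at 3.0 d, as a percentage of the starting material charged
* amount of target if the flask were left three thousand times as long, in percent of the starting material charged

- The contradiction was plain at once. With the catalyst held at its charge, the forward capture of starting material has a half-life of 0.34 h, and free catalyst has a lifetime, the inverse of its death constant, of 3.02 h. That is 9.00 half-lives, yet I expected most of the starting material to survive.
- The capture mostly reverses: catalyst intermediate A returns at 0.660 s⁻¹, while partner takes it forward at 0.0550 s⁻¹. I therefore treated it as a pre-equilibrium and did the same for catalyst intermediate B.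
- Turnover and catalyst death then both scale with free catalyst, which cancels from their ratio. So I worked in powers of ten. I defined L as the decades by which the catalyst charge can lower the partner before it dies: the catalyst charge, times the sum over both routes of rate constant, equilibrium constant and substrate, divided by the death constant and ln 10.
- The routes gave 1.10 L mol⁻¹ s⁻¹ and 0.338 L mol⁻¹ s⁻¹, so the target's share was 76.5% and L was 0.591.
- Partner destroys the impurity on a timescale of 3.70 h, a little longer than the catalyst's lifetime, so I let the two losses run together. Both are first order in partner, so their decades add. For the impurity's decades I divided its charge by ln 10 and by the partner charge lowered by half of L, which gave 0.171.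
- Those decades together took 0.0414 M of partner. I assumed the impurity's whole charge was among it, and applying the target's share to the remainder gave 24.0%, below the ceiling of 50.0%. The reading lies 23.8 lifetimes in, so I gave that figure for each of the three answers.
- The forecast said 21%, 21% and 21%: “waiting longer adds almost nothing”.
- The flask gave 22.1%, 22.1% and 22.2%, and at 3.00 d it still held 20% of its partner, a fall of 0.699 decades against my 0.762. At fixed equivalents and loading, L scales with the square of concentration, so the more dilute neighbour flask, at 0.025 M, has L of 0.0369. With its partner held whole, that L gives 3.12% of target, and the neighbour flask read 2.49%.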